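**Assumptions**
- (6Z) is read from the SMILES: the C1 CH2OH and the allylic CH2 (C1') are cis across the trisubstituted alkene next to the butenolide. The other trisubstituted alkene is E.
- The butenolide C5 is (R) by CIP analysis of the target SMILES (O > C4 > C1' > H).
- RAMP delivers the (R)-alkylated dioxanone in the Enders alkylation (step 10). By analogy with acyclic SAMP-hydrazone alkylations, SAMP would give (S), so SAMP is the switch if the opposite sense is obtained.

**Retrosynthesis**
1. The butenolide (the only ring formed) comes last from an α-hydroxy ketone and Ph3P=C=C=O (ester ylide, then intramolecular Wittig).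
2. The α-hydroxy ketone comes from Enders RAMP-hydrazone α-alkylation of 2,2-dimethyl-1,3-dioxan-5-one (a dihydroxyacetone surrogate) with a Z-allylic bromide. This forms C5–C1' and sets C5.
3. The Z-allylic bromide comes from propargyl alcohol by Cu-catalysed carbomagnesation with a homoallylic Grignard, iodination, TBDPS protection, then I/Li exchange and CH2O.
4. The trimethylcyclohexene is carried in from β-ionone. The E-trisubstituted alkene comes from a Julia cyclopropylcarbinyl-to-homoallyl bromide rearrangement.

## Route

**Step 1**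
Reactants: 1 β-ionone
Product: 2 dihydro-β-ionone
Conditions: H2 (1 atm), 5% Pd/C, EtOAc, rt, stop at 1 equiv H2
Reagents that add atoms: none
Why: the disubstituted enone C=C is hydrogenated much faster than the tetrasubstituted ring alkene or the ketone (chemoselective hydrogenation).

**Step 2**
Reactants: 2 dihydro-β-ionone; 3 cyclopropylmagnesium bromide
Product: 4 2-cyclopropyl-4-(2,6,6-trimethylcyclohex-1-enyl)butan-2-ol
Conditions: THF, 0 °C to rt; then aq. NH4Cl
Reagents that add atoms: cyclopropylmagnesium bromide, Br[Mg]C1CC1
Why: Grignard 1,2-addition to the methyl ketone gives the tertiary cyclopropylcarbinol.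

**Step 3**
Reactants: 4
Product: 5 (E)-1-bromo-4-methyl-6-(2,6,6-trimethylcyclohex-1-enyl)hex-3-ene
Conditions: 48% aq. HBr, Et2O, 0 °C, 30 min; then AgNO3-silica chromatography
Reagents that add atoms: hydrogen bromide, Br
Why: Julia cyclopropylcarbinyl-cation to homoallyl-bromide rearrangement opens the ring through a chair-like transition state to give mainly the E-trisubstituted alkene (about 9:1 E:Z), and the E isomer is isolated by chromatography on AgNO3-silica.

**Step 4**
Reactants: 5
Product: 6 (E)-homoallylic Grignard reagent (made in situ)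
Conditions: Mg turnings, THF, 30 °C
Reagents that add atoms: magnesium, [Mg]
Why: standard Grignard formation. The homoallyl Grignard does not cyclise at this temperature.

**Step 5**
Reactants: 6 (3 equiv); 7 propargyl alcohol
Product: 8 (Z)-3-iodo-2-alkylprop-2-en-1-ol
Conditions: CuI (10 mol%), THF, 0 °C to rt, 12 h; then I2, –78 to 0 °C
Reagents that add atoms: iodine, II
Why: Cu-catalysed carbomagnesation of the propargyl alkoxide puts R at C2 and Mg at C3. The five-membered O–Mg chelate holds Mg cis to CH2O, so iodination gives the Z-vinyl iodide (I cis to CH2OH), which sets the Z alkene.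

**Step 6**
Reactants: 8
Product: 9 TBDPS ether of 8
Conditions: TBDPSCl, imidazole, DMF, rt
Reagents that add atoms: tert-butyldiphenylsilyl chloride, CC(C)(C)[Si](Cl)(c1ccccc1)c1ccccc1
Why: silylation gives a robust ether that survives the later organolithium, base and mild-acid steps.

**Step 7**
Reactants: 9; 10 formaldehyde
Product: 11 (Z)-allylic alcohol
Conditions: t-BuLi (2.1 equiv), Et2O, –78 °C; then gaseous CH2O, –78 to 0 °C
Reagents that add atoms: formaldehyde, C=O
Why: I/Li exchange is stereoretentive (the second equivalent of t-BuLi destroys the t-BuI formed), and the vinyllithium adds to CH2O to give the C1' carbinol with Z geometry retained.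

**Step 8**
Reactants: 11
Product: 12 (Z)-allylic bromide
Conditions: CBr4, PPh3, CH2Cl2, 0 °C, 30 min; use crude
Reagents that add atoms: carbon tetrabromide, BrC(Br)(Br)Br
Why: Appel SN2 substitution of a primary allylic alcohol gives the bromide without alkene isomerisation or SN2'.

**Step 9**
Reactants: 13 2,2-dimethyl-1,3-dioxan-5-one; 14 RAMP
Product: 15 RAMP hydrazone of 13
Conditions: benzene, 4 Å MS, 60 °C, 12 h (no acid catalyst)
Reagents that add atoms: none
Why: hydrazone condensation installs the chiral auxiliary. No acid is used so that the acetonide survives.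

**Step 10**
Reactants: 15; 12
Product: 16 alkylated RAMP hydrazone, (4R) at the dioxane
Conditions: LDA, THF, 0 °C, 3 h; then 12, –100 °C to rt
Reagents that add atoms: none
Why: Enders azaenolate alkylation. The ring fixes the azaenolate geometry, the Li-chelated RAMP auxiliary directs the face of attack by the allylic bromide, and the new C5–C1' bond sets the (R) centre.

**Step 11**
Reactants: 16
Product: 17 (4R)-4-alkyl-2,2-dimethyl-1,3-dioxan-5-one
Conditions: sat. aq. oxalic acid, Et2O, rt, 4 h
Reagents that add atoms: water, O
Why: mild two-phase hydrazone hydrolysis. There is no ozone or oxidant, so the three alkenes survive, and the acetonide, TBDPS ether and α-stereocentre are untouched.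

**Step 12**
Reactants: 17
Product: 18 (R)-α,α'-dihydroxy ketone
Conditions: Dowex 50WX8 (H+), MeOH, rt, short reaction time; use crude immediately
Reagents that add atoms: none
Why: acid-catalysed acetonide transketalisation (acetone is lost, both hydroxyl oxygens are the original ring oxygens). TBDPS and the alkenes survive, and the short time at rt limits enolisation at the α-centre.

**Step 13**
Reactants: 18
Product: 19 primary TBDPS ether with free secondary α-OH
Conditions: TBDPSCl (1.05 equiv), imidazole, CH2Cl2/DMF, 0 °C
Reagents that add atoms: tert-butyldiphenylsilyl chloride, CC(C)(C)[Si](Cl)(c1ccccc1)c1ccccc1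
Why: bulky TBDPSCl silylates the primary OH selectively. The secondary C5–OH must stay free so that the ylide ester forms on it and the ring closes through C5–O.

**Step 14**
Reactants: 19; 20 (triphenylphosphoranylidene)ketene
Product: 21 bis-TBDPS butenolide
Conditions: toluene, 60–80 °C
Reagents that add atoms: (triphenylphosphoranylidene)ketene, O=C=C=P(c1ccccc1)(c1ccccc1)c1ccccc1
Why: the secondary OH adds to the ketene to give an ester ylide, which undergoes intramolecular Wittig with the ketone (Bestmann butenolide synthesis). Conditions are neutral, ring closure forms the C3=C4 alkene, and C5 is not touched.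

**Step 15**
Reactants: 21
Product: 22 (6Z)-neomanoalide
Conditions: TBAF (4 equiv), AcOH (4 equiv), THF, 0 °C to rt, 12–24 h
Reagents that add atoms: none
Why: AcOH-buffered fluoride cleaves both TBDPS ethers (Si–F formation). The buffering suppresses γ-deprotonation of the butenolide, so C5 does not racemise or isomerise.

## Compound list
1 | β-ionone | CC(=O)/C=C/C1=C(C)CCCC1(C)C | starting material
2 | dihydro-β-ionone | CC(=O)CCC1=C(C)CCCC1(C)C | intermediate
3 | cyclopropylmagnesium bromide | Br[Mg]C1CC1 | starting material
4 | 2-cyclopropyl-4-(2,6,6-trimethylcyclohex-1-enyl)butan-2-ol | CC(O)(C1CC1)CCC1=C(C)CCCC1(C)C | intermediate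
5 | (E)-1-bromo-4-methyl-6-(2,6,6-trimethylcyclohex-1-enyl)hex-3-ene | BrCC/C=C(\C)CCC1=C(C)CCCC1(C)C | intermediate
6 | (E)-homoallylic Grignard reagent from 5 | Br[Mg]CC/C=C(\C)CCC1=C(C)CCCC1(C)C | intermediate
7 | propargyl alcohol | C#CCO | starting material
8 | (Z)-3-iodo-2-alkylprop-2-en-1-ol | OC/C(=C\I)CC/C=C(\C)CCC1=C(C)CCCC1(C)C | intermediate
9 | TBDPS ether of 8 | CC(C)(C)[Si](c1ccccc1)(c1ccccc1)OC/C(=C\I)CC/C=C(\C)CCC1=C(C)CCCC1(C)C | intermediate
10 | formaldehyde | C=O | starting material
11 | (Z)-allylic alcohol | CC(C)(C)[Si](c1ccccc1)(c1ccccc1)OC/C(=C\CO)CC/C=C(\C)CCC1=C(C)CCCC1(C)C | intermediate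
12 | (Z)-allylic bromide | CC(C)(C)[Si](c1ccccc1)(c1ccccc1)OC/C(=C\CBr)CC/C=C(\C)CCC1=C(C)CCCC1(C)C | intermediate
13 | 2,2-dimethyl-1,3-dioxan-5-one | CC1(C)OCC(=O)CO1 | starting material
14 | RAMP | NN1CCC[C@@H]1COC | starting material
15 | RAMP hydrazone of 13 | CC1(C)OCC(=NN2CCC[C@@H]2COC)CO1 | intermediate
16 | alkylated hydrazone (4R) | CC1(C)OCC(=NN2CCC[C@@H]2COC)[C@@H](C/C=C(\CO[Si](c3ccccc3)(c3ccccc3)C(C)(C)C)CC/C=C(\C)CCC3=C(C)CCCC3(C)C)O1 | intermediate
17 | (4R)-4-alkyl-2,2-dimethyl-1,3-dioxan-5-one | CC1(C)OCC(=O)[C@@H](C/C=C(\CO[Si](c2ccccc2)(c2ccccc2)C(C)(C)C)CC/C=C(\C)CCC2=C(C)CCCC2(C)C)O1 | intermediate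
18 | (R)-α,α'-dihydroxy ketone | OCC(=O)[C@@H](C/C=C(\CO[Si](c2ccccc2)(c2ccccc2)C(C)(C)C)CC/C=C(\C)CCC2=C(C)CCCC2(C)C)O | intermediate
19 | mono-TBDPS α-hydroxy ketone | CC(C)(C)[Si](c1ccccc1)(c1ccccc1)OCC(=O)[C@@H](C/C=C(\CO[Si](c2ccccc2)(c2ccccc2)C(C)(C)C)CC/C=C(\C)CCC2=C(C)CCCC2(C)C)O | intermediate
20 | (triphenylphosphoranylidene)ketene | O=C=C=P(c1ccccc1)(c1ccccc1)c1ccccc1 | starting material
21 | bis-TBDPS butenolide | CC1=C(CC/C(C)=C/CC/C(=C/C[C@H]2OC(=O)C=C2CO[Si](c3ccccc3)(c3ccccc3)C(C)(C)C)CO[Si](c3ccccc3)(c3ccccc3)C(C)(C)C)C(C)(C)CCC1 | intermediate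
22 | (6Z)-neomanoalide | CC1=C(CC/C(C)=C/CC/C(=C/C[C@H]2OC(=O)C=C2CO)CO)C(C)(C)CCC1 | target

## Totals
Total steps: 15. Longest linear sequence: 14 (from β-ionone, steps 1–8 and 10–15). The hydrazone formation in step 9 is a parallel branch.

## Three steps most likely to fail
1. **Step 3 (Julia rearrangement).** Aqueous HBr may attack the tetrasubstituted ring alkene or give poor E/Z selectivity.
   Fallback (different approach): Wittig olefination of ketone 2 with Ph3P=CH(CH2)2OTBS, separate E/Z on AgNO3-silica, remove TBS, then Appel bromination to give 5.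
2. **Step 10 (Enders alkylation).** The hindered Z-allylic bromide may give low yield or SN2' product, and the facial sense is assumed.
   Fallback (different approach): Evans alkylation of the N-(PMB-oxyacetyl) oxazolidinone with 12, using the auxiliary enantiomer that gives the (R) centre. Then form the Weinreb amide, add LiCH2OTBDPS (from Bu3SnCH2OTBDPS and n-BuLi) to give the α-PMBO ketone, and remove PMB with DDQ to reach 19 directly.
3. **Step 12 (acetonide removal).** The free α,α'-dihydroxy ketone may epimerise at C5 through an enediol, dimerise, or undergo α-ketol isomerisation.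
   Fallback (different approach): Takai–Lombardo methylenation of 17 to remove the ketone, then acetonide removal, selective primary TBDPS protection, acryloylation of the secondary OH, and Grubbs-II ring-closing metathesis to the butenolide. Global TBAF/AcOH then gives 22.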